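**Retrosynthetic overview**
- Target ⇐ its N,N'-di-Boc derivative (acidolysis last).
- Di-Boc 2-iminoimidazolidine ⇐ open-chain di-Boc guanidine of 2,5-dibromotryptamine, by disconnecting the benzylic C–N bond. Forward, this is a catalytic enantioselective dehydrogenative ring closure: DDQ generates the 3-alkylidene-3H-indole and a chiral phosphoric acid directs the guanidine nitrogen, so ring and stereocentre arise together from an unfunctionalised CH2.
- 2,5-Dibromo guanidine ⇐ (C2–Br, NBS) 5-bromotryptamine guanidine ⇐ 5-bromotryptamine + di-Boc amidine-transfer reagent.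
- Ring order: the indole is bought; the 2-aminoimidazoline is the only ring made (step 3), following the tryptamine → guanidine → oxidative closure logic presumed in nature.

Assumption: 5-bromotryptamine (free base) and N,N'-di-Boc-1H-pyrazole-1-carboxamidine are taken as inexpensive catalogue materials.
Assumption: the facial sense of the phosphoric acid cannot be predicted with certainty; the route is written with (R)-TRIP giving the (R)-product, and (S)-TRIP is used instead if the first analytical run shows the opposite sense.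

The target stereocentre is (R): priorities N > CH2N > indolyl > H.

**Step 1**
Reactants: 1 5-bromotryptamine; 2 N,N'-di-Boc-1H-pyrazole-1-carboxamidine
Product: 3 N-[2-(5-bromo-1H-indol-3-yl)ethyl]-N',N''-bis(tert-butoxycarbonyl)guanidine
Conditions: 2 (1.05 equiv), THF, rt, 12 h
Reagents that add atoms: N,N'-di-Boc-1H-pyrazole-1-carboxamidine (2), CC(C)(C)OC(=O)NC(=NC(=O)OC(C)(C)C)n1cccn1
Why: Amidine transfer (guanylation) to the primary amine with pyrazole as leaving group; the indole N–H and the aryl bromide do not react.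

**Step 2**
Reactants: 3 N-[2-(5-bromo-1H-indol-3-yl)ethyl]-N',N''-bis(tert-butoxycarbonyl)guanidine; 4 N-bromosuccinimide
Product: 5 N-[2-(2,5-dibromo-1H-indol-3-yl)ethyl]-N',N''-bis(tert-butoxycarbonyl)guanidine
Conditions: NBS (1.0 equiv), CH2Cl2/AcOH 10:1, 0 °C, dark, 1 h
Reagents that add atoms: N-bromosuccinimide (4), O=C1CCC(=O)N1Br
Why: Electrophilic aromatic bromination of a 3-substituted indole goes to C2; the 5-bromo benzenoid ring is deactivated and the non-basic di-Boc guanidine is a poor competing nucleophile under mildly acidic conditions.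

**Step 3**
Reactants: 5 N-[2-(2,5-dibromo-1H-indol-3-yl)ethyl]-N',N''-bis(tert-butoxycarbonyl)guanidine
Product: 7 tert-butyl (5R)-2-[(tert-butoxycarbonyl)imino]-5-(2,5-dibromo-1H-indol-3-yl)imidazolidine-1-carboxylate, via alkylideneindolenine 6 (not isolated)
Conditions: DDQ (1.1 equiv, portionwise), (R)-TRIP (10 mol%), 4 Å MS, CH2Cl2, −30 → 0 °C
Reagents that add atoms: none
Why: Proposed new method: DDQ abstracts hydride from the indole-activated benzylic CH2 (Yonemitsu-type dehydrogenation) to give the 2-bromo-3-alkylidene-3H-indole 6, with the C2 bromine blocking side reactions at C2; (R)-TRIP protonates the indolenine nitrogen and hydrogen-bonds the Boc–N–H of the guanidine, so the 5-exo-trig aza-Michael addition to the exocyclic carbon occurs on one face inside a chiral ion pair, re-aromatising the indole and setting the (R) centre; the closest known chemistry is DDQ oxidative cyclisation of N-acyltryptamines to 5-(indol-3-yl)oxazolines, together with chiral-phosphoric-acid-catalysed enantioselective additions to 3-alkylideneindolenines generated in situ and DDQ-driven asymmetric cross-dehydrogenative couplings of 3-benzylindoles.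

**Step 4**
Reactants: 7 tert-butyl (5R)-2-[(tert-butoxycarbonyl)imino]-5-(2,5-dibromo-1H-indol-3-yl)imidazolidine-1-carboxylate
Product: 9 (R)-4-(2,5-dibromo-1H-indol-3-yl)-4,5-dihydro-1H-imidazol-2-amine, via trifluoroacetate salt 8 (not isolated)
Conditions: TFA/CH2Cl2 1:2 (anhydrous), 0 °C → rt, 3 h; evaporate; cold 1 M NaOH, extract with CHCl3/iPrOH 3:1
Reagents that add atoms: none
Why: Acidolytic N-Boc cleavage (tert-butyl cation loss, then decarboxylation) leaves the aryl bromides untouched, and the protonated guanidinium on a doubly bromine-deactivated indole is a poor leaving group, so the benzylic centre is retained before basic work-up frees the guanidine.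

The ee of 7 is measured by chiral HPLC; 7 is recrystallised if enrichment is needed.

**Compound list**
1 | 5-bromotryptamine | NCCc1c[nH]c2ccc(Br)cc12 | starting material
2 | N,N'-di-Boc-1H-pyrazole-1-carboxamidine | CC(C)(C)OC(=O)NC(=NC(=O)OC(C)(C)C)n1cccn1 | starting material
3 | N-[2-(5-bromo-1H-indol-3-yl)ethyl]-N',N''-bis(tert-butoxycarbonyl)guanidine | CC(C)(C)OC(=O)NC(=NC(=O)OC(C)(C)C)NCCc1c[nH]c2ccc(Br)cc12 | intermediate
4 | N-bromosuccinimide | O=C1CCC(=O)N1Br | starting material
5 | N-[2-(2,5-dibromo-1H-indol-3-yl)ethyl]-N',N''-bis(tert-butoxycarbonyl)guanidine | CC(C)(C)OC(=O)NC(=NC(=O)OC(C)(C)C)NCCc1c(Br)[nH]c2ccc(Br)cc12 | intermediate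
6 | N-[2-(2,5-dibromo-3H-indol-3-ylidene)ethyl]-N',N''-bis(tert-butoxycarbonyl)guanidine (alkylideneindolenine, alkene geometry undefined, present as its N-protonated phosphate ion pair) | CC(C)(C)OC(=O)NC(=NC(=O)OC(C)(C)C)NCC=C1C(Br)=Nc2ccc(Br)cc21 | intermediate
7 | tert-butyl (5R)-2-[(tert-butoxycarbonyl)imino]-5-(2,5-dibromo-1H-indol-3-yl)imidazolidine-1-carboxylate | CC(C)(C)OC(=O)N=C1N(C(=O)OC(C)(C)C)[C@H](c2c(Br)[nH]c3ccc(Br)cc23)CN1 | intermediate
8 | (R)-4-(2,5-dibromo-1H-indol-3-yl)-4,5-dihydro-1H-imidazol-2-amine trifluoroacetate salt | NC1=N[C@H](c2c(Br)[nH]c3ccc(Br)cc23)CN1.OC(=O)C(F)(F)F | intermediate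
9 | (R)-4-(2,5-dibromo-1H-indol-3-yl)-4,5-dihydro-1H-imidazol-2-amine | NC1=N[C@H](c2c(Br)[nH]c3ccc(Br)cc23)CN1 | target

**Totals**
Total step count: 4. Longest linear sequence: 4 steps (1 → 3 → 5 → 7 → 9).

**Steps most likely to fail**

Step 3 (highest risk). The dibromo-indole may react sluggishly with DDQ, and an uncatalysed ring closure would erode ee. Other risks are over-oxidation of 7 and capture of 6 by adventitious water. The fallback gives up catalytic stereocontrol and sets out from 5. Treating 5 with DDQ (1.1 equiv) and diphenyl phosphate (10 mol%) in CH2Cl2 at rt gives racemic tert-butyl 2-[(tert-butoxycarbonyl)imino]-5-(2,5-dibromo-1H-indol-3-yl)imidazolidine-1-carboxylate F1. This is resolved by preparative chiral SFC on an amylose-type phase. The (R)-enantiomer is 7, where the route is rejoined, and tert-butyl (5S)-2-[(tert-butoxycarbonyl)imino]-5-(2,5-dibromo-1H-indol-3-yl)imidazolidine-1-carboxylate F2 is set aside.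

Step 2. Bromonium attack at C3 followed by closure of the side-chain N–H onto C2 (bromopyrroloindoline formation), or over-bromination, could compete. The fallback installs the C2 bromine before the guanidine exists, with the side-chain nitrogen fully masked, and sets out from 1. Heating 1 with phthalic anhydride in toluene (Dean–Stark) gives 2-[2-(5-bromo-1H-indol-3-yl)ethyl]isoindoline-1,3-dione F3. Bromination with 4 in CH2Cl2/AcOH at 0 °C gives 2-[2-(2,5-dibromo-1H-indol-3-yl)ethyl]isoindoline-1,3-dione F4. Hydrazine hydrate in EtOH at 60 °C releases 2,5-dibromotryptamine F5, which is guanylated with 2 as in step 1 to rejoin the route at 5.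

Step 4. Strong protic acid could ionise the indol-3-yl C–N bond (racemisation) or hydrolyse the 2-bromoindole to an oxindole. The fallback replaces Brønsted acidolysis with a silyl-transfer fragmentation under base-buffered aprotic conditions and sets out from 7. TMSOTf (4 equiv) and 2,6-lutidine (6 equiv) in CH2Cl2 at 0 °C convert both Boc groups into silyl carbamates, giving trimethylsilyl (5R)-5-(2,5-dibromo-1H-indol-3-yl)-2-{[(trimethylsilyloxy)carbonyl]imino}imidazolidine-1-carboxylate F6. Methanol then cleaves the silyl carbamates with loss of CO2 to give (R)-4-(2,5-dibromo-1H-indol-3-yl)-4,5-dihydro-1H-imidazol-2-amine trifluoromethanesulfonate salt F7. Cold 1 M NaOH work-up frees the base and rejoins the route at 9.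

**Further compounds**
F1 | step 3 | racemic tert-butyl 2-[(tert-butoxycarbonyl)imino]-5-(2,5-dibromo-1H-indol-3-yl)imidazolidine-1-carboxylate | CC(C)(C)OC(=O)N=C1N(C(=O)OC(C)(C)C)C(c2c(Br)[nH]c3ccc(Br)cc23)CN1
F2 | step 3 | tert-butyl (5S)-2-[(tert-butoxycarbonyl)imino]-5-(2,5-dibromo-1H-indol-3-yl)imidazolidine-1-carboxylate | CC(C)(C)OC(=O)N=C1N(C(=O)OC(C)(C)C)[C@@H](c2c(Br)[nH]c3ccc(Br)cc23)CN1
F3 | step 2 | 2-[2-(5-bromo-1H-indol-3-yl)ethyl]isoindoline-1,3-dione | O=C1c2ccccc2C(=O)N1CCc1c[nH]c2ccc(Br)cc12
F4 | step 2 | 2-[2-(2,5-dibromo-1H-indol-3-yl)ethyl]isoindoline-1,3-dione | O=C1c2ccccc2C(=O)N1CCc1c(Br)[nH]c2ccc(Br)cc12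
F5 | step 2 | 2,5-dibromotryptamine | NCCc1c(Br)[nH]c2ccc(Br)cc12
F6 | step 4 | trimethylsilyl (5R)-5-(2,5-dibromo-1H-indol-3-yl)-2-{[(trimethylsilyloxy)carbonyl]imino}imidazolidine-1-carboxylate | C[Si](C)(C)OC(=O)N=C1N(C(=O)O[Si](C)(C)C)[C@H](c2c(Br)[nH]c3ccc(Br)cc23)CN1
F7 | step 4 | (R)-4-(2,5-dibromo-1H-indol-3-yl)-4,5-dihydro-1H-imidazol-2-amine trifluoromethanesulfonate salt | NC1=N[C@H](c2c(Br)[nH]c3ccc(Br)cc23)CN1.OS(=O)(=O)C(F)(F)F
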